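| setting | Monday's | Sunday's | Thursday's | flask |
|---|---|---|---|---|
| starting complex | 0.55 M | 0.83 M | 1.1 M | 1.1 M |
| incoming ligand | 1 equiv | 1 equiv | 2 equiv | 1.00 equiv |
| capture agent | 0.055 M | 0.055 M | 0.055 M | 0.0550 M |
| remark | run made earlier | run made earlier | run made earlier |  |
| time |  |  |  | 2.5 d |

| run | time / h | complex with one exchanged / % | complex with two exchanged / % |
|---|---|---|---|
| Monday's | 5.00 | 16.4 | 39.8 |
| Monday's | 10.0 | 15.0 | 40.1 |
| Monday's | 15.0 | 13.3 | 38.3 |
| Monday's | 20.0 | 11.8 | 38.8 |
| Monday's | 25.0 | 12.7 | 38.1 |
| Monday's | 30.0 | 10.7 | 39.2 |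
| Monday's | 40.0 | 10.0 | 35.1 |
| Sunday's | 3.00 | 15.6 | 41.0 |
| Sunday's | 4.00 | 17.0 | 42.3 |
| Sunday's | 6.00 | 14.4 | 41.4 |
| Sunday's | 10.0 | 13.8 | 41.4 |
| Sunday's | 15.0 | 13.6 | 40.8 |
| Sunday's | 25.0 | 12.1 | 38.3 |
| Sunday's | 40.0 | 13.9 | 40.0 |
| Thursday's | 8.00 | 1.6 | 94.2 |
| Thursday's | 15.0 | 0.9 | 96.4 |
| Thursday's | 20.0 | 0 | 97.3 |
| Thursday's | 30.0 | 0.3 | 96.4 |
| Thursday's | 40.0 | 1.3 | 93.5 |

(each reading ± 1 percentage point)

- a reading or a percentage of complex with two exchanged counts all its forms, free or not

* equivalents of incoming ligand to starting complex, everything else as given, that leave most complex with one exchanged at 2.5 d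
* the amount of complex with one exchanged then, in percent of the starting complex charged
* the amount of complex with one exchanged with the amounts as given

1. A ratio of two rate constants was my scale: that of the second exchange over that of the first, r. Both rates carry the incoming ligand as a factor, so it cancels from their ratio, and one-exchanged = (start − start^r)/(r − 1), as fractions of the charge. Two equal independent sites are the zero of this scale: r = 0.5, with half of the complex one-exchanged at 1 equiv.

2. Sunday's first two readings and Monday's first averaged 16.3% one-exchanged and 41.0% two-exchanged, which by difference put starting complex at 42.6%. Solving the formula gave r = 3.25, this selectivity factor standing above the zero.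

3. In this reckoning one-exchanged peaks where the two rates are equal, at 59.2% starting complex and 18.2% one-exchanged, which takes 0.633 equiv of incoming ligand.

4. The capture agent came to 5.00% of the complex in this flask. Monday's one-exchanged read 6.4 percentage points lower at 40.0 h than at its first reading, and I took that fall as capture. Subtracting the whole charge of capture agent of this flask, I expected 13.2% at best and 11.3% as charged.

The forecast differed from my reckoning, with 1.05 equiv, 13.7% and 13.4%, adding that “the ranges are wide”.

The flask gave 0.649 equiv, 14.0% and 12.0%.

    starting complex + incoming ligand → leaving ligand + complex with one exchanged (k = 3.50 × 10⁻⁴ L mol⁻¹ s⁻¹)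
    complex with one exchanged + capture agent → trapped intermediate (k = 1.10 × 10⁻⁴ L mol⁻¹ s⁻¹)
    complex with two exchanged → over-reaction product (k = 8.90 × 10⁻⁶ s⁻¹)
    complex with one exchanged + incoming ligand → leaving ligand + complex with two exchanged (k = 0.00110 L mol⁻¹ s⁻¹)
    crystals ⇌ complex with two exchanged, rate k5*(cs5 - [complex with two exchanged]) while solid is left; crystals form when [complex with two exchanged] > cs5 (solubility = 20.0 mM, k = 0.0670 s⁻¹)

On this flask, r applied to the 41.6% of starting complex gives 15.9%, and its one-exchanged and trapped intermediate add to 16.8%. The neighbouring flask charged 1.70 equiv of incoming ligand. The ligand balance with r, dropping the power term of 0.109%, gives 12.3% starting complex and 5.45% one-exchanged before capture. That flask held 11.9% starting complex, 3.38% trapped intermediate and 2.91% complex with one exchanged.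

All runs come from a simulation on assumed constants, noise included.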